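**Plan**
- Retrosynthesis: the C2–Br and C3–Br bonds are cut first (C2–Br back to a C2 carboxyl group, C3–Br back to C3–H). The indole is then taken back to an indoline-2-carboxylate, and its five-membered ring is opened at N1–C7a and C3–C3a.
- Enabling feature: C7a and C3a are neighbouring carbons of the benzene ring, each flanked by a bromine (at C7 and C4). They are therefore the two ends of the triple bond of a symmetric 3,6-dibromobenzyne, and either orientation of an N–C–C partner gives the same 4,7-dibromo pattern.
- Forward, first half: a commercial dibromophenol is converted into the ortho-silylaryl triflate (O-silylation, retro-Brook shift, triflation). Fluoride then releases the aryne, which is annulated with an N-Boc dehydroalanine ester; this closes the nitrogen ring, the only ring formed in the route.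
- Forward, second half: Boc removal, dehydrogenation, saponification and a final bromination with bromodecarboxylation turn C3–H and the C2 ester handle into the last two C–Br bonds.
- Stereochemistry: the target is achiral. The single stereocentre that appears (C2 of the indoline) is formed racemic and is erased on aromatisation.

Key step: step 4

Remark on the chemistry: the two indoline intermediates are racemates; one enantiomer (S) is drawn in their SMILES, and no control is needed because the centre disappears in step 6.

**Route**

Step 1
Reactants: 1 2,5-dibromophenol; 2 hexamethyldisilazane (HMDS)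
Product: 3 (2,5-dibromophenoxy)trimethylsilane
Conditions: HMDS (0.7 equiv), THF, 65 °C; evaporate, use crude
Reagents that add atoms: hexamethyldisilazane, C[Si](C)(C)N[Si](C)(C)C
Why: O-silylation of a phenol with a disilazane is a routine silyl ether formation driven by loss of volatile ammonia, and it places the trimethylsilyl group on oxygen ready for the migration in step 2.

Step 2
Reactants: 3 (2,5-dibromophenoxy)trimethylsilane
Product: 6 3,6-dibromo-2-(trimethylsilyl)phenol, via 3,6-dibromo-2-(trimethylsilyloxy)phenyllithium 4 (not isolated), via lithium 3,6-dibromo-2-(trimethylsilyl)phenoxide 5 (not isolated)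
Conditions: LiN(iPr)2 (1.2 equiv), THF, −78 °C; then sat. aq. NH4Cl, −78 °C to rt
Reagents that add atoms: none
Why: Directed ortho-lithiation followed by retro-Brook (anionic 1,3 O-to-C silyl) rearrangement: the C6 proton, the only one flanked by the siloxy group and a bromine, is the most acidic, the hindered amide removes it without bromine–lithium exchange, and silicon should intercept the aryllithium intramolecularly before lithium bromide can be lost, with the strong O–Li bond of the phenoxide as driving force.

Step 3
Reactants: 6 3,6-dibromo-2-(trimethylsilyl)phenol; 7 trifluoromethanesulfonic anhydride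
Product: 8 3,6-dibromo-2-(trimethylsilyl)phenyl trifluoromethanesulfonate
Conditions: Tf2O (1.3 equiv), pyridine (2.5 equiv), CH2Cl2, 0 °C
Reagents that add atoms: trifluoromethanesulfonic anhydride, O=S(=O)(OS(=O)(=O)C(F)(F)F)C(F)(F)F
Why: O-triflation of a phenol with triflic anhydride and pyridine is standard, tolerates the ortho C–Si bond under these buffered cold conditions, and completes the ortho-silylaryl triflate that serves as the aryne precursor.

Step 4
Reactants: 8 3,6-dibromo-2-(trimethylsilyl)phenyl trifluoromethanesulfonate; 9 methyl 2-[(tert-butoxycarbonyl)amino]acrylate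
Product: 11 rac-1-tert-butyl 2-methyl 4,7-dibromoindoline-1,2-dicarboxylate, via 3,6-dibromobenzyne 10 (not isolated)
Conditions: 9 (1.5 equiv), Bu4N[Ph3SiF2] (tetrabutylammonium difluorotriphenylsilicate, 1.5 equiv, added in portions), THF, 23 °C
Reagents that add atoms: methyl 2-[(tert-butoxycarbonyl)amino]acrylate, C=C(NC(=O)OC(C)(C)C)C(=O)OC
Why: Fluoride from Bu4N[Ph3SiF2] attacks silicon in 8 and the carbanion so released expels triflate, a far better leaving group than the neighbouring bromide, giving 3,6-dibromobenzyne 10. The carbamate nitrogen of 9 adds to one aryne carbon (N1–C7a) and the resulting aryl anion adds to the acrylate CH2 terminus (C3–C3a) in a formal 5-endo-trig conjugate addition, or the two bonds form in a concerted ene-type manner, closing the five-membered ring and leaving an ester enolate that is protonated at C2. The closest known reaction type is the fluoride-triggered formal (3+2) annulation of ortho-silylaryl triflate-derived arynes with N-carbamoyl dehydroamino esters to indoline-2-carboxylates, applied here to a dihalogenated aryne. The C2 stereocentre arises from unselective protonation of the planar enolate, so no element controls it and 11 is racemic, which is of no consequence because step 6 removes the centre. Regioselectivity needs no control, since the aryne has a mirror plane bisecting the triple bond and both termini carry an ortho bromine, so either orientation gives the 4,7-dibromo pattern. The selectivity that is needed, ring closure ahead of bromide loss or proton quench of the ortho-bromoaryl anion, rests on the Michael acceptor held in place on nitrogen, the non-basic anhydrous fluoride source and the low standing aryne concentration from portionwise fluoride addition.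

Step 5
Reactants: 11 rac-1-tert-butyl 2-methyl 4,7-dibromoindoline-1,2-dicarboxylate
Product: 12 rac-methyl 4,7-dibromoindoline-2-carboxylate
Conditions: CF3CO2H/CH2Cl2 (1:4), 0 °C to rt; aq. NaHCO3 work-up
Reagents that add atoms: none
Why: Acidolytic Boc cleavage (loss of the tert-butyl cation as 2-methylpropene, then decarboxylation of the carbamic acid) frees the indoline N–H needed for the dehydrogenation, while the methyl ester and the aryl bromides are inert to trifluoroacetic acid.

Step 6
Reactants: 12 rac-methyl 4,7-dibromoindoline-2-carboxylate
Product: 13 methyl 4,7-dibromo-1H-indole-2-carboxylate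
Conditions: DDQ (1.3 equiv), toluene, 80 °C
Reagents that add atoms: none
Why: Quinone dehydrogenation of an N–H indoline (hydride abstraction next to nitrogen, then proton loss) is driven by aromatisation to the indole and removes the racemic C2 centre.

Step 7
Reactants: 13 methyl 4,7-dibromo-1H-indole-2-carboxylate; 14 lithium hydroxide
Product: 16 4,7-dibromo-1H-indole-2-carboxylic acid, via lithium 4,7-dibromo-1H-indole-2-carboxylate 15 (not isolated)
Conditions: LiOH·H2O (3 equiv), THF/MeOH/H2O (3:1:1), 40 °C; then 1 M HCl to pH 2
Reagents that add atoms: lithium hydroxide, [Li+].[OH-]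
Why: Saponification of an indole-2-carboxylate by hydroxide addition–elimination at the ester carbonyl is routine, leaves the aryl bromides untouched, and the free acid is released on acidification.

Step 8
Reactants: 16 4,7-dibromo-1H-indole-2-carboxylic acid; 17 N-bromosuccinimide (NBS)
Product: 19 2,3,4,7-tetrabromo-1H-indole, via 3,4,7-tribromo-1H-indole-2-carboxylic acid 18 (not isolated)
Conditions: NBS (2.1 equiv), LiOAc (0.2 equiv), dry DMF, 0 °C to rt, dark; aq. Na2S2O3 quench
Reagents that add atoms: N-bromosuccinimide, O=C1CCC(=O)N1Br
Why: Electrophilic bromination at the nucleophilic C3 is followed by ipso-bromodecarboxylation at C2 (a Hunsdiecker-type electrophilic halodecarboxylation, established for indole-2-carboxylic acids with electrophilic halogen sources), in which the carboxylate leaves as CO2 in place of a proton, while the deactivated C5 and C6 positions should stay untouched.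

**Compound list**
1 | 2,5-dibromophenol | Oc1cc(Br)ccc1Br | starting material
2 | hexamethyldisilazane | C[Si](C)(C)N[Si](C)(C)C | starting material
3 | (2,5-dibromophenoxy)trimethylsilane | C[Si](C)(C)Oc1cc(Br)ccc1Br | intermediate
4 | 3,6-dibromo-2-(trimethylsilyloxy)phenyllithium | C[Si](C)(C)Oc1c([Li])c(Br)ccc1Br | intermediate (not isolated)
5 | lithium 3,6-dibromo-2-(trimethylsilyl)phenoxide | [Li+].[O-]c1c(Br)ccc(Br)c1[Si](C)(C)C | intermediate (not isolated)
6 | 3,6-dibromo-2-(trimethylsilyl)phenol | Oc1c(Br)ccc(Br)c1[Si](C)(C)C | intermediate
7 | trifluoromethanesulfonic anhydride | O=S(=O)(OS(=O)(=O)C(F)(F)F)C(F)(F)F | starting material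
8 | 3,6-dibromo-2-(trimethylsilyl)phenyl trifluoromethanesulfonate | C[Si](C)(C)c1c(Br)ccc(Br)c1OS(=O)(=O)C(F)(F)F | intermediate
9 | methyl 2-[(tert-butoxycarbonyl)amino]acrylate | C=C(NC(=O)OC(C)(C)C)C(=O)OC | starting material
10 | 3,6-dibromobenzyne (1,4-dibromo-2,3-didehydrobenzene) | BrC1=CC=C(Br)C#C1 | intermediate (not isolated)
11 | rac-1-tert-butyl 2-methyl 4,7-dibromoindoline-1,2-dicarboxylate (racemate, S enantiomer drawn) | COC(=O)[C@@H]1Cc2c(Br)ccc(Br)c2N1C(=O)OC(C)(C)C | intermediate
12 | rac-methyl 4,7-dibromoindoline-2-carboxylate (racemate, S enantiomer drawn) | COC(=O)[C@@H]1Cc2c(Br)ccc(Br)c2N1 | intermediate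
13 | methyl 4,7-dibromo-1H-indole-2-carboxylate | COC(=O)c1cc2c(Br)ccc(Br)c2[nH]1 | intermediate
14 | lithium hydroxide | [Li+].[OH-] | starting material
15 | lithium 4,7-dibromo-1H-indole-2-carboxylate | [Li+].[O-]C(=O)c1cc2c(Br)ccc(Br)c2[nH]1 | intermediate (not isolated)
16 | 4,7-dibromo-1H-indole-2-carboxylic acid | OC(=O)c1cc2c(Br)ccc(Br)c2[nH]1 | intermediate
17 | N-bromosuccinimide | O=C1CCC(=O)N1Br | starting material
18 | 3,4,7-tribromo-1H-indole-2-carboxylic acid | OC(=O)c1[nH]c2c(Br)ccc(Br)c2c1Br | intermediate (not isolated)
19 | 2,3,4,7-tetrabromo-1H-indole | Brc1[nH]c2c(Br)ccc(Br)c2c1Br | target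

**Totals**
Total step count: 8
Longest linear sequence: 8 steps (1 to 19; 9 and the reagents are commercial)

**Steps most likely to fail**

Step 4 (aryne annulation). After N-arylation, the ortho-bromoaryl anion may be protonated, or may expel bromide, before the geometrically demanding five-membered closure. The outcome would be N-arylation without C–C bond formation, or aryne-relay oligomerisation. The fallback sets out from 8 and comes back at 16. It keeps the same two bonds but makes them one after the other.
- Methyl pyruvate is condensed with 4-methylbenzenesulfonohydrazide in methanol to give methyl 2-{2-[(4-methylphenyl)sulfonyl]hydrazinylidene}propanoate F1.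
- The aryne 10 released from 8 (CsF, MeCN, rt) is trapped by the sulfonamide nitrogen of F1. This is an aryne N-arylation in which the aryl anion only needs a proton, which the medium supplies. It should give methyl 2-{2-(2,5-dibromophenyl)-2-[(4-methylphenyl)sulfonyl]hydrazinylidene}propanoate F2 and so makes N1–C7a.
- Fischer indolisation of F2 (BF3·OEt2, MeCN, reflux) forms C3–C3a at the only free ortho position, with loss of ammonia. It should give methyl 4,7-dibromo-1-[(4-methylphenyl)sulfonyl]-1H-indole-2-carboxylate F3.
- KOH in aqueous methanol at 60 °C, then HCl, cleaves both the N-sulfonyl group and the ester and returns acid 16. Steps 5 to 7 are bypassed.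

Step 8 (bromination with bromodecarboxylation). The reaction may stall after C3 bromination because ipso attack at C2 of the electron-poor tribromo acid is slow. Alternatively, surplus reagent may over-oxidise the product to oxindole-type material. The fallback sets out from 16 and comes back at 19. It separates decarboxylation from bromination.
- Protodecarboxylation of 16 (Ag2CO3 10 mol %, AcOH cat., DMSO, 120 °C) should give 4,7-dibromo-1H-indole F4.
- F4 is dibrominated with NBS (2.05 equiv, DMF, 0 °C). Bromination occurs first at C3 and then at C2, by the 3-bromoindolenine and 1,2-shift pathway usual for 3-substituted indoles, to give 19.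

Step 2 (lithiation and silyl migration). The ortho-bromoaryllithium 4 may lose lithium bromide or scramble bromine positions (halogen dance) before the silyl shift. The amide may also attack silicon and simply desilylate the ether. The fallback sets out from 1 and comes back at 6. It replaces the migrating silyl group by an external electrophile trapped in situ.
- Phenol 1 is protected (chloromethyl methyl ether, iPr2NEt, CH2Cl2) as 1,4-dibromo-2-(methoxymethoxy)benzene F5.
- LiN(iPr)2 is added at −78 °C to F5 premixed with excess Me3SiCl, so that the C6 anion is silylated as it forms. This should give [3,6-dibromo-2-(methoxymethoxy)phenyl]trimethylsilane F6.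
- The acetal is removed with dilute HCl in methanol at rt, conditions the electron-poor aryl silane should survive, to return phenol 6.

**Further compounds**
F1 | step 4 | methyl 2-{2-[(4-methylphenyl)sulfonyl]hydrazinylidene}propanoate (C=N geometry immaterial) | COC(=O)C(C)=NNS(=O)(=O)c1ccc(C)cc1
F2 | step 4 | methyl 2-{2-(2,5-dibromophenyl)-2-[(4-methylphenyl)sulfonyl]hydrazinylidene}propanoate (C=N geometry immaterial) | COC(=O)C(C)=NN(c1cc(Br)ccc1Br)S(=O)(=O)c1ccc(C)cc1
F3 | step 4 | methyl 4,7-dibromo-1-[(4-methylphenyl)sulfonyl]-1H-indole-2-carboxylate | COC(=O)c1cc2c(Br)ccc(Br)c2n1S(=O)(=O)c1ccc(C)cc1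
F4 | step 8 | 4,7-dibromo-1H-indole | Brc1ccc(Br)c2[nH]ccc12
F5 | step 2 | 1,4-dibromo-2-(methoxymethoxy)benzene | COCOc1cc(Br)ccc1Br
F6 | step 2 | [3,6-dibromo-2-(methoxymethoxy)phenyl]trimethylsilane | COCOc1c(Br)ccc(Br)c1[Si](C)(C)C
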